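**Plan**
- Retrosynthesis cuts, in order: the two ester C–O bonds (C3, C9), the C7–C11 bond (isopropenyl), then C8–C9 and C5–C10 together, then C6–C7 (sp2–sp2 coupling) and C3–C4 (propargylation).
- Enabling feature: ring B (C5–C10) holds a two-carbon edge C9–C10 opposite a four-carbon arc C5–C6–C7–C8. With C6=C7 restored (the enone of the C8 ketone), this is a cyclohexene, and the C1–C4 arc of ring A is the tether, so both rings can close from one chain.
- The vicinal C8=O/C9–O pair is carried as two C–B bonds: a dienylboronate (C8) and an alkenylborane (C9) that also activates the dienophile; both are oxidised afterwards.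
- Forward: propargylation joins C3–C4, carboalumination and Suzuki coupling build the (E,E)-diene, and hydroboration then triggers an intramolecular Diels–Alder reaction that closes rings A and B at once. Allylic oxidation, two esterifications and α-isopropenylation finish the route.
- Stereochemistry: C4 and C3 come from but-3-yn-2-ol through a chiral allenylstannane. C5, C10 and C9 come from the cycloaddition (alkene geometries, chair tether, endo boron). C7 comes from C–C bond formation anti to the angular methyl.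

Key step: step 9

Remark: locants are those of the eremophilane skeleton (decalin C1–C10, C14 on C5, C15 on C4, C11–C13 on C7; β is the face of C14). All bicyclic intermediates are trans-fused with 4β,5β-dimethyl and 10α-H; the target is the (3R,4R,5R,7S,9S,10R) isomer.

**Route**

Step 1
Reactants: 1 silyl alkynol 5-(trimethylsilyl)pent-4-yn-1-ol
Product: 2 aldehyde 5-(trimethylsilyl)pent-4-ynal
Conditions: PhI(OAc)2 (1.1 equiv), TEMPO (10 mol %), CH2Cl2, rt
Reagents that add atoms: none
Why: Nitroxyl-catalysed oxidation of a primary alcohol should stop at the aldehyde and leave the silylalkyne untouched.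

Step 2
Reactants: 3 but-3-yn-2-ol as a single enantiomer
Product: 4 but-3-yn-2-yl methanesulfonate
Conditions: MsCl, Et3N, CH2Cl2, −78 °C to 0 °C
Reagents that add atoms: methanesulfonyl chloride CS(=O)(=O)Cl
Why: O-sulfonylation does not involve the stereocentre, so the configuration is retained.

Step 3
Reactants: 4 but-3-yn-2-yl methanesulfonate
Product: 5 tributyl(buta-1,2-dien-1-yl)stannane
Conditions: Bu3SnH, LiN(iPr)2, THF, 0 °C; CuBr·SMe2, −78 °C; then 4, −78 °C
Reagents that add atoms: tributyltin hydride CCCC[SnH](CCCC)CCCC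
Why: anti-SN2′ displacement of a propargylic sulfonate by a stannylcopper reagent should transfer the central chirality of 4 to the axis of the allene.

Step 4
Reactants: 2 aldehyde 5-(trimethylsilyl)pent-4-ynal; 5 tributyl(buta-1,2-dien-1-yl)stannane, the enantiomer that gives (3R,4R)-6
Product: 6 diynol (3R,4R)-3-methyl-8-(trimethylsilyl)octa-1,7-diyn-4-ol
Conditions: BF3·OEt2 (1.2 equiv), CH2Cl2, −78 °C; aqueous work-up
Reagents that add atoms: none
Why: Lewis-acid-promoted SE2′ addition of a chiral allenylstannane to an aldehyde through an open transition state; attack anti to tin should set the methyl-bearing carbon (C4, R) from the axis of the chosen enantiomer, and the syn preference of the BF3 variant should set the carbinol (C3, R).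

Step 5
Reactants: 6 diynol (3R,4R)-3-methyl-8-(trimethylsilyl)octa-1,7-diyn-4-ol
Product: 7 silyl ether tert-butyldimethyl{[(3R,4R)-3-methyl-8-(trimethylsilyl)octa-1,7-diyn-4-yl]oxy}silane
Conditions: TBSOTf, 2,6-lutidine, CH2Cl2, 0 °C
Reagents that add atoms: tert-butyldimethylsilyl trifluoromethanesulfonate CC(C)(C)[Si](C)(C)OS(=O)(=O)C(F)(F)F
Why: Standard silylation of a hindered secondary alcohol; the ether later sits equatorial on the tether and survives the borane, basic peroxide and acylation steps.

Step 6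
Reactants: 7 silyl ether tert-butyldimethyl{[(3R,4R)-3-methyl-8-(trimethylsilyl)octa-1,7-diyn-4-yl]oxy}silane
Product: 9 vinyl iodide tert-butyl{[(1E,3R,4R)-1-iodo-2,3-dimethyl-8-(trimethylsilyl)oct-1-en-7-yn-4-yl]oxy}dimethylsilane, via alkenylalane 8 (not isolated)
Conditions: Cp2ZrCl2 (0.5 equiv), AlMe3 (3 equiv), CH2Cl2, 0 °C to rt; then I2, THF, −30 °C
Reagents that add atoms: trimethylaluminium C[Al](C)C; iodine II
Why: Zirconium-catalysed syn-carboalumination of the terminal alkyne (Negishi carboalumination) should place the methyl (C14) on C5 and aluminium on C6 cis to it; iodinolysis with retention gives the E iodide (tether trans to iodine), and the silyl-capped alkyne reacts far more slowly.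

Step 7
Reactants: 9 vinyl iodide tert-butyl{[(1E,3R,4R)-1-iodo-2,3-dimethyl-8-(trimethylsilyl)oct-1-en-7-yn-4-yl]oxy}dimethylsilane; 10 (E)-1,2-bis(4,4,5,5-tetramethyl-1,3,2-dioxaborolan-2-yl)ethene
Product: 11 dienylboronate 2-[(1E,3E,5R,6R)-6-(tert-butyldimethylsilyloxy)-4,5-dimethyl-10-(trimethylsilyl)deca-1,3-dien-9-yn-1-yl]-4,4,5,5-tetramethyl-1,3,2-dioxaborolane
Conditions: Pd(PPh3)4 (5 mol %), 10 (3 equiv), 3 M aq. K3PO4, THF, 45 °C
Reagents that add atoms: none
Why: Stereoretentive Suzuki–Miyaura coupling; the excess of the bis-boronate should favour mono-coupling, so the (E,E)-diene is formed with the second boron left on C8 as the precursor of the C8 oxygen.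

Step 8
Reactants: 11 dienylboronate 2-[(1E,3E,5R,6R)-6-(tert-butyldimethylsilyloxy)-4,5-dimethyl-10-(trimethylsilyl)deca-1,3-dien-9-yn-1-yl]-4,4,5,5-tetramethyl-1,3,2-dioxaborolane
Product: 12 dienyne 2-[(1E,3E,5R,6R)-6-(tert-butyldimethylsilyloxy)-4,5-dimethyldeca-1,3-dien-9-yn-1-yl]-4,4,5,5-tetramethyl-1,3,2-dioxaborolane
Conditions: K2CO3 (0.3 equiv), MeOH, rt
Reagents that add atoms: none
Why: Methanolysis of the alkynyl C–Si bond is selective over the silyl ether and the pinacol boronate and frees the terminal alkyne (C9≡C10).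

Step 9
Reactants: 12 dienyne 2-[(1E,3E,5R,6R)-6-(tert-butyldimethylsilyloxy)-4,5-dimethyldeca-1,3-dien-9-yn-1-yl]-4,4,5,5-tetramethyl-1,3,2-dioxaborolane
Product: 15 diol 3α-(tert-butyldimethylsilyloxy)-11,12,13-trinoreremophil-6-ene-8α,9α-diol, via alkenylborane 13 (not isolated), via cycloadduct 14 (not isolated)
Conditions: BH3·SMe2 (1.1 equiv), cyclohexene (2.2 equiv), THF, 0 °C [gives (C6H11)2BH]; 12, 0 °C to rt; dilute to 0.02 M, 50 °C; then 3 M aq. NaOH, 30% H2O2, 0 °C to rt
Reagents that add atoms: hydrogen peroxide OO (both hydroxyl oxygens of 15); dicyclohexylborane C1CCCCC1BC1CCCCC1 (boron and cyclohexyl groups kept only in 13 and 14)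
Why: Syn-hydroboration of the terminal alkyne gives the (E)-alkenyldicyclohexylborane 13, whose vacant boron p orbital lowers the alkene LUMO, and a concerted but asynchronous intramolecular [4+2] with the (E,E)-dienylboronate (C5=C6–C7=C8) then forms C5–C10 (leading bond, from the nucleophilic trisubstituted diene terminus to the β-carbon of the vinylborane) and C8–C9; the closest known reaction types are the Diels–Alder reactions of dialkyl(vinyl)boranes and the type 1 intramolecular Diels–Alder reaction of 1,3,9-decatrienes. Ring A closes in the fused mode through the C1–C4 tether by the C5–C10 bond (chair-like six-membered tether), and ring B is the cyclohexene of the cycloaddition, closed by both new bonds. C5 and C10 (trans fusion, 10α-H) should follow from the endo position of boron under the diene (boron–diene secondary overlap) combined with the chair tether, and the π-face from C3–OTBS and C4–CH3 both lying equatorial on that chair, the alternative trans transition state having both axial. C9 (9α) follows from the E geometry of 13 (suprafacial addition) and is kept by oxidation with retention, and C8 (8α, destroyed later) from the E geometry of the dienylboronate. The step needs trans over cis fusion, one π-face and alkyne-selective hydroboration; these should be secured by the endo preference of the dialkylboryl group, the two equatorial tether substituents and the bulky (C6H11)2BH, which leaves the hindered dienylboronate alone, while the Z-methyl on C5 only slows the reaction, hence dilution and mild heating.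

Step 10
Reactants: 15 diol 3α-(tert-butyldimethylsilyloxy)-11,12,13-trinoreremophil-6-ene-8α,9α-diol
Product: 16 hydroxy enone 3α-(tert-butyldimethylsilyloxy)-9α-hydroxy-11,12,13-trinoreremophil-6-en-8-one
Conditions: MnO2 (activated, 20 equiv), CH2Cl2, rt
Reagents that add atoms: none
Why: MnO2 oxidises only allylic alcohols, so the C8 hydroxyl (allylic to C6=C7) should become the enone carbonyl while the C9 hydroxyl is kept; this differentiates the two boron-derived oxygens and removes the C8 stereocentre.

Step 11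
Reactants: 16 hydroxy enone 3α-(tert-butyldimethylsilyloxy)-9α-hydroxy-11,12,13-trinoreremophil-6-en-8-one; 17 (E)-3-methylpent-2-enoic acid
Product: 18 ester 3α-(tert-butyldimethylsilyloxy)-8-oxo-11,12,13-trinoreremophil-6-en-9α-yl (E)-3-methylpent-2-enoate
Conditions: DCC (1.5 equiv), DMAP (0.2 equiv), CH2Cl2, 0 °C to rt
Reagents that add atoms: none
Why: Steglich esterification of the only free hydroxyl; C9 is α to the ketone, but its equatorial (9α) configuration is the thermodynamically preferred one, so epimerisation is not a threat.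

Step 12
Reactants: 18 ester 3α-(tert-butyldimethylsilyloxy)-8-oxo-11,12,13-trinoreremophil-6-en-9α-yl (E)-3-methylpent-2-enoate
Product: 19 alcohol 3α-hydroxy-8-oxo-11,12,13-trinoreremophil-6-en-9α-yl (E)-3-methylpent-2-enoate
Conditions: HF·pyridine, THF, 0 °C to rt
Reagents that add atoms: none
Why: Buffered fluoride cleaves the silyl ether without base, so neither acyl migration nor enolisation of the α-acyloxy enone is expected.

Step 13
Reactants: 19 alcohol 3α-hydroxy-8-oxo-11,12,13-trinoreremophil-6-en-9α-yl (E)-3-methylpent-2-enoate; 20 angelic acid (Z)-2-methylbut-2-enoic acid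
Product: 22 diester 3α-angeloyloxy-8-oxo-11,12,13-trinoreremophil-6-en-9α-yl (E)-3-methylpent-2-enoate, via mixed anhydride 21 (not isolated)
Conditions: 20, 2,4,6-trichlorobenzoyl chloride, Et3N, toluene, rt; then 19, 75 °C
Reagents that add atoms: 2,4,6-trichlorobenzoyl chloride O=C(Cl)c1c(Cl)cc(Cl)cc1Cl (atoms kept only in 21)
Why: Yamaguchi esterification through the mixed anhydride, run without a nucleophilic catalyst, is the established way to acylate hindered secondary alcohols with angelic acid while keeping the Z geometry.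

Step 14
Reactants: 22 diester 3α-angeloyloxy-8-oxo-11,12,13-trinoreremophil-6-en-9α-yl (E)-3-methylpent-2-enoate
Product: 23 silyl enol ether 3α-angeloyloxy-8-(dimethylphenylsilyloxy)-11,12,13-trinoreremophil-7-en-9α-yl (E)-3-methylpent-2-enoate
Conditions: [(Ph3P)CuH]6 (5 mol %), PhMe2SiH (1.5 equiv), toluene, 0 °C to rt
Reagents that add atoms: dimethylphenylsilane C[SiH](C)c1ccccc1
Why: Copper hydride-catalysed conjugate reduction (1,4-hydrosilylation) delivers hydride to C6 and traps the enolate on oxygen, fixing the enol ether at C7=C8; the two trisubstituted enoate esters should react far more slowly than the β-monosubstituted enone.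

Step 15
Reactants: 23 silyl enol ether 3α-angeloyloxy-8-(dimethylphenylsilyloxy)-11,12,13-trinoreremophil-7-en-9α-yl (E)-3-methylpent-2-enoate; 24 2-bromopropene
Product: 26 target (3R,4R,5R,7S,9S,10R)-3-angeloyloxy-9-[(E)-3-methylpent-2-enoyloxy]eremophil-11-en-8-one, via tin enolate 25 (not isolated)
Conditions: Bu3SnF (1.1 equiv), Pd2(dba)3 (2.5 mol %), P(t-Bu)3 (6 mol %), 24 (3 equiv), toluene, 70 °C, sealed tube
Reagents that add atoms: tributyltin fluoride CCCC[Sn](F)(CCCC)CCCC (tin kept only in 25)
Why: Palladium-catalysed α-alkenylation of a ketone through its tin enolate: fluoride-driven Si-to-Sn exchange gives 25, which transmetalates to the isopropenylpalladium bromide formed by oxidative addition of 24 to zerovalent palladium, and reductive elimination forms C7–C11; palladium should bind C7 on the α-face because the β-face is blocked by the syn-axial C14 methyl, so the isopropenyl group ends equatorial (7S), the epimer favoured both kinetically and thermodynamically, under neutral conditions that should avoid conjugation of the new alkene.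

**Compound list**

1 | 5-(trimethylsilyl)pent-4-yn-1-ol | C[Si](C)(C)C#CCCCO | starting material
2 | 5-(trimethylsilyl)pent-4-ynal | C[Si](C)(C)C#CCCC=O | intermediate
3 | but-3-yn-2-ol (single enantiomer; hand of 3, 4 and 5 not drawn) | CC(O)C#C | starting material
4 | but-3-yn-2-yl methanesulfonate | CC(OS(C)(=O)=O)C#C | intermediate
5 | tributyl(buta-1,2-dien-1-yl)stannane | CC([H])=C=C([H])[Sn](CCCC)(CCCC)CCCC | intermediate
6 | (3R,4R)-3-methyl-8-(trimethylsilyl)octa-1,7-diyn-4-ol | C[Si](C)(C)C#CCC[C@@H](O)[C@H](C)C#C | intermediate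
7 | tert-butyldimethyl{[(3R,4R)-3-methyl-8-(trimethylsilyl)octa-1,7-diyn-4-yl]oxy}silane | C[Si](C)(C)C#CCC[C@@H](O[Si](C)(C)C(C)(C)C)[C@H](C)C#C | intermediate
8 | [(1E,3R,4R)-4-(tert-butyldimethylsilyloxy)-2,3-dimethyl-8-(trimethylsilyl)oct-1-en-7-yn-1-yl]dimethylalumane | C[Si](C)(C)C#CCC[C@@H](O[Si](C)(C)C(C)(C)C)[C@H](C)/C(C)=C/[Al](C)C | intermediate (not isolated)
9 | tert-butyl{[(1E,3R,4R)-1-iodo-2,3-dimethyl-8-(trimethylsilyl)oct-1-en-7-yn-4-yl]oxy}dimethylsilane | C[Si](C)(C)C#CCC[C@@H](O[Si](C)(C)C(C)(C)C)[C@H](C)/C(C)=C/I | intermediate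
10 | (E)-1,2-bis(4,4,5,5-tetramethyl-1,3,2-dioxaborolan-2-yl)ethene | CC1(C)OB(/C=C/B2OC(C)(C)C(C)(C)O2)OC1(C)C | starting material
11 | 2-[(1E,3E,5R,6R)-6-(tert-butyldimethylsilyloxy)-4,5-dimethyl-10-(trimethylsilyl)deca-1,3-dien-9-yn-1-yl]-4,4,5,5-tetramethyl-1,3,2-dioxaborolane | C[Si](C)(C)C#CCC[C@@H](O[Si](C)(C)C(C)(C)C)[C@H](C)/C(C)=C/C=C/B1OC(C)(C)C(C)(C)O1 | intermediate
12 | 2-[(1E,3E,5R,6R)-6-(tert-butyldimethylsilyloxy)-4,5-dimethyldeca-1,3-dien-9-yn-1-yl]-4,4,5,5-tetramethyl-1,3,2-dioxaborolane | C#CCC[C@@H](O[Si](C)(C)C(C)(C)C)[C@H](C)/C(C)=C/C=C/B1OC(C)(C)C(C)(C)O1 | intermediate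
13 | dicyclohexyl[(1E,5R,6R,7E,9E)-5-(tert-butyldimethylsilyloxy)-6,7-dimethyl-10-(4,4,5,5-tetramethyl-1,3,2-dioxaborolan-2-yl)deca-1,7,9-trien-1-yl]borane | C1CCCCC1B(C1CCCCC1)/C=C/CC[C@@H](O[Si](C)(C)C(C)(C)C)[C@H](C)/C(C)=C/C=C/B1OC(C)(C)C(C)(C)O1 | intermediate (not isolated)
14 | 3α-(tert-butyldimethylsilyloxy)-9α-(dicyclohexylboryl)-8α-(4,4,5,5-tetramethyl-1,3,2-dioxaborolan-2-yl)-11,12,13-trinoreremophil-6-ene | C1=C[C@]2(C)[C@@H](C)[C@H](O[Si](C)(C)C(C)(C)C)CC[C@H]2[C@H](B(C3CCCCC3)C3CCCCC3)[C@@H]1B4OC(C)(C)C(C)(C)O4 | intermediate (not isolated)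
15 | 3α-(tert-butyldimethylsilyloxy)-11,12,13-trinoreremophil-6-ene-8α,9α-diol | C1=C[C@]2(C)[C@@H](C)[C@H](O[Si](C)(C)C(C)(C)C)CC[C@H]2[C@H](O)[C@@H]1O | intermediate
16 | 3α-(tert-butyldimethylsilyloxy)-9α-hydroxy-11,12,13-trinoreremophil-6-en-8-one | O=C1C=C[C@]2(C)[C@@H](C)[C@H](O[Si](C)(C)C(C)(C)C)CC[C@H]2[C@@H]1O | intermediate
17 | (E)-3-methylpent-2-enoic acid | CC/C(C)=C/C(=O)O | starting material
18 | 3α-(tert-butyldimethylsilyloxy)-8-oxo-11,12,13-trinoreremophil-6-en-9α-yl (E)-3-methylpent-2-enoate | O=C1C=C[C@]2(C)[C@@H](C)[C@H](O[Si](C)(C)C(C)(C)C)CC[C@H]2[C@@H]1OC(=O)/C=C(\C)CC | intermediate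
19 | 3α-hydroxy-8-oxo-11,12,13-trinoreremophil-6-en-9α-yl (E)-3-methylpent-2-enoate | O=C1C=C[C@]2(C)[C@@H](C)[C@H](O)CC[C@H]2[C@@H]1OC(=O)/C=C(\C)CC | intermediate
20 | angelic acid, (Z)-2-methylbut-2-enoic acid | C/C=C(/C)C(=O)O | starting material
21 | (Z)-2-methylbut-2-enoic 2,4,6-trichlorobenzoic anhydride | C/C=C(/C)C(=O)OC(=O)c1c(Cl)cc(Cl)cc1Cl | intermediate (not isolated)
22 | 3α-angeloyloxy-8-oxo-11,12,13-trinoreremophil-6-en-9α-yl (E)-3-methylpent-2-enoate | O=C1C=C[C@]2(C)[C@@H](C)[C@H](OC(=O)/C(C)=C\C)CC[C@H]2[C@@H]1OC(=O)/C=C(\C)CC | intermediate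
23 | 3α-angeloyloxy-8-(dimethylphenylsilyloxy)-11,12,13-trinoreremophil-7-en-9α-yl (E)-3-methylpent-2-enoate | C[Si](C)(c1ccccc1)OC1=CC[C@]2(C)[C@@H](C)[C@H](OC(=O)/C(C)=C\C)CC[C@H]2[C@@H]1OC(=O)/C=C(\C)CC | intermediate
24 | 2-bromopropene | CC(Br)=C | starting material
25 | 3α-angeloyloxy-8-(tributylstannyloxy)-11,12,13-trinoreremophil-7-en-9α-yl (E)-3-methylpent-2-enoate | CCCC[Sn](CCCC)(CCCC)OC1=CC[C@]2(C)[C@@H](C)[C@H](OC(=O)/C(C)=C\C)CC[C@H]2[C@@H]1OC(=O)/C=C(\C)CC | intermediate (not isolated)
26 | (3R,4R,5R,7S,9S,10R)-3-angeloyloxy-9-[(E)-3-methylpent-2-enoyloxy]eremophil-11-en-8-one (CNP0301161.1) | C=C(C)[C@@H]1C[C@]2(C)[C@@H](C)[C@H](OC(=O)/C(C)=C\C)CC[C@H]2[C@H](OC(=O)/C=C(\C)CC)C1=O | target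

**Totals**
Total step count: 15. Longest linear sequence: 14 steps (from 3 through steps 2 to 15).

**Steps most likely to fail**

Step 9. The cycloaddition may be too slow next to redistribution of the alkenylborane, or cis fusion or the wrong π-face may compete if endo and tether control are weak. The fallback sets out from 12 and comes back at 15. A cationic rhodium catalyst ([Rh(cod)Cl]2, AgSbF6, ClCH2CH2Cl, rt to 50 °C) should effect the intramolecular [4+2] of the diene–yne with the alkyne as the 2π partner. This gives the cyclohexa-1,4-diene 3α-(tert-butyldimethylsilyloxy)-8α-(pinacolboryl)-11,12,13-trinoreremophila-6,9-diene F1, with C5 and the bicycle in place. Hydroboration of its trisubstituted C9=C10 bond (BH3·SMe2, THF, 0 °C) from the α-face, anti to the vicinal angular methyl, should then put hydrogen on C10 and boron on C9; C6=C7 is shielded by the quaternary C5 and the boron-bearing C8. NaOH/H2O2 oxidises both C–B bonds to 15.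

Step 15. β-Hydride elimination of the palladium enolate back to enone 22, slow reductive elimination at the hindered C7, or drift of the new alkene into conjugation may intervene. The fallback sets out from 23 and comes back at 26. A TiCl4-mediated Mukaiyama aldol addition of 23 to 1-(phenylselanyl)propan-2-one (CH2Cl2, −78 °C) should give the β-hydroxy selenide 7α-[2-hydroxy-1-(phenylselanyl)propan-2-yl] ketone F2, with C7 attacked from the α-face; the configuration at the carbinol carbon is immaterial. MsCl/Et3N (CH2Cl2, 0 °C) then eliminates the hydroxyl and selanyl groups regiospecifically to the C11=C12 alkene without touching C7–H.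

Step 10. Oxidation of the pseudo-axial allylic alcohol may be slow, and glycol cleavage of the cis-diol on MnO2 may compete. The fallback sets out from 15 and comes back at 18 by inverting the order. The more accessible equatorial 9α-hydroxyl is acylated first (17, DCC, DMAP, CH2Cl2, −20 °C) to the hydroxy ester 3α-(tert-butyldimethylsilyloxy)-8α-hydroxy-11,12,13-trinoreremophil-6-en-9α-yl (E)-3-methylpent-2-enoate F3. The remaining allylic 8α-hydroxyl is then oxidised with Dess–Martin periodinane buffered with NaHCO3.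

**Further compounds**
F1 | step 9 | 3α-(tert-butyldimethylsilyloxy)-8α-(4,4,5,5-tetramethyl-1,3,2-dioxaborolan-2-yl)-11,12,13-trinoreremophila-6,9-diene | C1=C[C@]2(C)[C@@H](C)[C@H](O[Si](C)(C)C(C)(C)C)CCC2=C[C@@H]1B3OC(C)(C)C(C)(C)O3
F2 | step 15 | (3R,4R,5R,7S,9S,10R)-3-angeloyloxy-7-[2-hydroxy-1-(phenylselanyl)propan-2-yl]-9-[(E)-3-methylpent-2-enoyloxy]-11,12,13-trinoreremophilan-8-one (carbinol epimers) | CC(O)(C[Se]c1ccccc1)[C@@H]1C[C@]2(C)[C@@H](C)[C@H](OC(=O)/C(C)=C\C)CC[C@H]2[C@H](OC(=O)/C=C(\C)CC)C1=O
F3 | step 10 | 3α-(tert-butyldimethylsilyloxy)-8α-hydroxy-11,12,13-trinoreremophil-6-en-9α-yl (E)-3-methylpent-2-enoate | C1=C[C@]2(C)[C@@H](C)[C@H](O[Si](C)(C)C(C)(C)C)CC[C@H]2[C@H](OC(=O)/C=C(\C)CC)[C@@H]1O
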